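**Retrosynthetic overview**

1. Target 12 ⇐ hydroxy-lactone acid 10, by β-elimination of the tertiary alcohol (gives the C3=C4 bond) and tert-butyl ester acidolysis. 10 ⇐ 9 by late ω-oxidation (CH2OH → CO2H).
2. The only ring is closed in one operation from the open-chain (R)-β-hydroxy ester 5 and methyl pyruvate 6. The C–C bond forms first (ester α-carbon → pyruvate C-2), then the C–O bond (C-3 oxygen → pyruvate C-1).
3. 5 ⇐ β-keto ester 4 by Noyori hydrogenation, which sets the single stereocentre.
4. 4 ⇐ 16-hexadecanolide 1 + tert-butyl acetate 2 by ring-opening Claisen condensation (C16 + C2). Both, and methyl pyruvate, are cheap commercial chemicals.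
5. Ring order: saturated γ-lactone in step 3, converted to the butenolide in step 5.

Assumption: the presumed biosynthesis is the one proposed for the lichesterinic/protolichesterinic acids — a 3-oxygenated C18 fatty acyl unit condenses through its α-carbon with C-2 of pyruvate, the C-3 oxygen lactonises onto the pyruvate carboxyl, dehydration gives the butenolide, and the chain end is ω-oxidised.

The target stereocentre (C-2 of the 2,5-dihydrofuran) is (R).

**Route**

Step 1
Reactants: 1 16-hexadecanolide (oxacycloheptadecan-2-one); 2 tert-butyl acetate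
Product: 4 tert-butyl 18-hydroxy-3-oxooctadecanoate, via tert-butyl acetate lithium enolate 3 (not isolated)
Conditions: 2 (3.0 eq), LDA (3.0 eq), THF, −78 °C; then 1, −78 → −20 °C; AcOH quench
Reagents that add atoms: none
Why: Crossed Claisen condensation — the ester enolate acylates on the lactone carbonyl, the ring opens to the ω-alkoxide, and the β-keto ester is at once deprotonated by a second equivalent of 3, which blocks a second addition; no stereocentre is formed.

Step 2
Reactants: 4 tert-butyl 18-hydroxy-3-oxooctadecanoate
Product: 5 tert-butyl (3R)-3,18-dihydroxyoctadecanoate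
Conditions: RuCl2[(R)-BINAP] (0.5 mol%), H2 (50 bar), MeOH, 50 °C
Reagents that add atoms: none
Why: Noyori asymmetric hydrogenation of a β-keto ester — (R)-BINAP–Ru reduces the ester-chelated ketone with the same facial sense as methyl acetoacetate → (R)-3-hydroxybutanoate, setting the only stereocentre as (3R) (high ee expected, upgradable by crystallisation), while the primary alcohol and tert-butyl ester are inert.

Step 3
Reactants: 5 tert-butyl (3R)-3,18-dihydroxyoctadecanoate; 6 methyl pyruvate (methyl 2-oxopropanoate)
Product: 9 tert-butyl (2R)-4-hydroxy-2-(15-hydroxypentadecyl)-4-methyl-5-oxooxolane-3-carboxylate, via trilithium alkoxide-enolate 7 (not isolated), via open-chain aldol adduct 8 (not isolated)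
Conditions: LDA (3.3 eq), THF, −78 → −25 °C; 6 (2.0 eq), −78 °C; AcOH quench; then PPTS (cat.), toluene, 40 °C
Reagents that add atoms: none
Why: Fráter–Seebach-type aldol addition followed by γ-lactonisation — the ester α-CH2 is the only C–H acid of 5 (both hydroxyls are masked in the flask as lithium alkoxides), the chelated alkoxide–enolate adds to the ketone of the α-keto ester, and the C-3 oxygen then acylates on the pyruvate ester to close the ring; the (R)-carbinol centre is not touched, and the two new centres (a mixture) are erased in step 5.

Step 4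
Reactants: 9 tert-butyl (2R)-4-hydroxy-2-(15-hydroxypentadecyl)-4-methyl-5-oxooxolane-3-carboxylate
Product: 10 15-[(2R)-3-(tert-butoxycarbonyl)-4-hydroxy-4-methyl-5-oxooxolan-2-yl]pentadecanoic acid
Conditions: TEMPO (0.2 eq), PhI(OAc)2 (2.5 eq), CH2Cl2/H2O (2:1), rt
Reagents that add atoms: water, O
Why: TEMPO/PhI(OAc)2 oxidation (oxoammonium catalysis) takes the primary alcohol through the aldehyde hydrate to the carboxylic acid; the tertiary alcohol cannot be oxidised and no stereocentre is involved.

Step 5
Reactants: 10 15-[(2R)-3-(tert-butoxycarbonyl)-4-hydroxy-4-methyl-5-oxooxolan-2-yl]pentadecanoic acid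
Product: 12 (2R)-2-(14-carboxytetradecyl)-4-methyl-5-oxo-2,5-dihydrofuran-3-carboxylic acid, via butenolide tert-butyl ester 11 (not isolated)
Conditions: MsCl (3 eq), Et3N (6 eq), CH2Cl2, −20 → 0 °C; then TFA/H2O (95:5), rt
Reagents that add atoms: none
Why: Sulfonate-mediated β-elimination then acidolysis — MsCl/Et3N (sulfene) mesylates the tertiary C-4 hydroxyl and the C-3 proton, α to the ester, is lost (E1cB/E2) to give the conjugated tetrasubstituted butenolide (any exo-methylene isomer is isomerised to the endo alkene by Et3N), after which TFA removes the tert-butyl group as isobutene; C-2 is not part of any bond made or broken and stays (R).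

**Compound list**

1 | 16-hexadecanolide (oxacycloheptadecan-2-one) | O=C1CCCCCCCCCCCCCCCO1 | starting material
2 | tert-butyl acetate | CC(=O)OC(C)(C)C | starting material
3 | lithium enolate of tert-butyl acetate | [Li+].C=C([O-])OC(C)(C)C | intermediate (not isolated)
4 | tert-butyl 18-hydroxy-3-oxooctadecanoate | OCCCCCCCCCCCCCCCC(=O)CC(=O)OC(C)(C)C | intermediate
5 | tert-butyl (3R)-3,18-dihydroxyoctadecanoate | OCCCCCCCCCCCCCCC[C@@H](O)CC(=O)OC(C)(C)C | intermediate
6 | methyl pyruvate (methyl 2-oxopropanoate) | COC(=O)C(C)=O | starting material
7 | trilithium alkoxide-enolate of 5 (both hydroxyls and the ester α-carbon deprotonated; (R) centre unchanged) | [Li+].[Li+].[Li+].[O-]CCCCCCCCCCCCCCC[C@@H]([O-])C=C([O-])OC(C)(C)C | intermediate (not isolated)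
8 | 1-tert-butyl 4-methyl 2-[(1R)-1,16-dihydroxyhexadecyl]-3-hydroxy-3-methylbutanedioate (open-chain aldol adduct, formed as its lithium alkoxide; C-2/C-3 mixture) | COC(=O)C(C)(O)C(C(=O)OC(C)(C)C)[C@H](O)CCCCCCCCCCCCCCCO | intermediate (not isolated)
9 | tert-butyl (2R)-4-hydroxy-2-(15-hydroxypentadecyl)-4-methyl-5-oxooxolane-3-carboxylate (C-3/C-4 diastereomer mixture, both removed later) | CC1(O)C(C(=O)OC(C)(C)C)[C@@H](CCCCCCCCCCCCCCCO)OC1=O | intermediate
10 | 15-[(2R)-3-(tert-butoxycarbonyl)-4-hydroxy-4-methyl-5-oxooxolan-2-yl]pentadecanoic acid (C-3/C-4 mixture) | CC1(O)C(C(=O)OC(C)(C)C)[C@@H](CCCCCCCCCCCCCCC(=O)O)OC1=O | intermediate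
11 | 15-[(2R)-3-(tert-butoxycarbonyl)-4-methyl-5-oxo-2,5-dihydrofuran-2-yl]pentadecanoic acid | CC1=C(C(=O)OC(C)(C)C)[C@@H](CCCCCCCCCCCCCCC(=O)O)OC1=O | intermediate (not isolated)
12 | (2R)-2-(14-carboxytetradecyl)-4-methyl-5-oxo-2,5-dihydrofuran-3-carboxylic acid (CNP0256645.1) | CC1=C(C(=O)O)[C@@H](CCCCCCCCCCCCCCC(=O)O)OC1=O | target

**Totals**

Total step count: 5. Longest linear sequence: 5 steps (from 1).

**Steps most likely to fail, with fallbacks**

Step 3 (polyanion aldol–lactonisation) carries the most risk. The trianion can enolise methyl pyruvate or trigger its self-condensation, the ω-alkoxide can add to or be acylated by the keto ester, and the tertiary aldolate can revert before the lactone closes. The fallback sets out from 4 and returns at 9. It moves the C–C bond formation one stage earlier, onto the far more acidic β-keto ester. Soft enolisation of 4 (MgBr2·OEt2, i-Pr2NEt, CH2Cl2, 0 °C) and addition to methyl pyruvate 6 gives the aldol adduct tert-butyl 18-hydroxy-2-(2-hydroxy-1-methoxy-1-oxopropan-2-yl)-3-oxooctadecanoate F1 as a diastereomer mixture. Hydrogenation of F1 with RuCl2[(R)-BINAP]/H2 in MeOH then reduces the ketone with the same catalyst-controlled facial sense. The new (R)-hydroxyl closes onto the methyl ester with loss of methanol to give 9, where the route continues.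

Step 5 (elimination and deprotection) is the second risk. Et3N could erode the ee of the butenolide through its 2-oxidofuran, and mesylation of the hindered tertiary α-hydroxy lactone may be slow. The ω-carboxylate is also transiently converted by the excess MsCl into a mixed anhydride, which the wet TFA must hydrolyse back. The fallback sets out from 10 and returns at 12. It reverses the order and avoids amine base. TFA/CH2Cl2 first cleaves the tert-butyl ester of 10 to the diacid (2R)-2-(14-carboxytetradecyl)-4-hydroxy-4-methyl-5-oxooxolane-3-carboxylic acid F2. Heating F2 in acetic anhydride (70–80 °C) dehydrates the β-hydroxy acid through its mixed anhydride, as in the classical citramalic → citraconic conversion. Aqueous work-up (THF/H2O) then returns the free diacid 12.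

Step 1 (ring-opening Claisen) is the third. The excess enolate may simply enolise the macrolide (1 recovered), or conversion may be incomplete at the low temperature needed to keep the tert-butyl acetate enolate intact. The fallback sets out from 1 and returns at 4. Half-reduction of 1 with DIBAL-H (CH2Cl2, −78 °C) gives 16-hydroxyhexadecanal F3. Homologation of F3 with tert-butyl diazoacetate under SnCl2 catalysis (Roskamp reaction, CH2Cl2, rt, loss of N2) gives 4.

Further compounds
F1 | step 3 | tert-butyl 18-hydroxy-2-(2-hydroxy-1-methoxy-1-oxopropan-2-yl)-3-oxooctadecanoate | COC(=O)C(C)(O)C(C(=O)OC(C)(C)C)C(=O)CCCCCCCCCCCCCCCO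
F2 | step 5 | (2R)-2-(14-carboxytetradecyl)-4-hydroxy-4-methyl-5-oxooxolane-3-carboxylic acid | CC1(O)C(C(=O)O)[C@@H](CCCCCCCCCCCCCCC(=O)O)OC1=O
F3 | step 1 | 16-hydroxyhexadecanal | OCCCCCCCCCCCCCCCC=O
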